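## The problem

The target **14** is a trans-2-aryl-3-methyl-2,3-dihydro-1,4-benzodioxine. Ring A (the benzo ring, with OMe at C5 and an E-propenyl group at C7) is joined through O1 and O4 to the dioxane ring B; C2 carries ring C (4-hydroxy-3,5-dimethoxyphenyl) and C3 a methyl group. The two adjacent stereocentres, C2 (R) and C3 (R), are trans. Either can direct the other only during a ring closure, so one has to be set by a catalyst on an open-chain compound and the second relayed from it. The two ring oxygens are not equivalent: O4 sits on C4a, next to the C5 methoxy group and para to C7, and O1 sits on C8a. The catechol oxygens of ring A must therefore be told apart, or the aryl and methyl groups end up transposed. The free phenol of ring C is para to the benzylic C2–O1 bond and can expel O1 as a quinone methide under acid, base or oxidation, which would scramble C2. The E-propenyl group on ring A is an electron-rich styrene that does not survive acid, radicals, electrophiles or hydrogenation and must be introduced late. The feature that makes the key step possible is that C3 carries CH3, H and O4 next to C2. This is the Markovnikov adduct of the C4a hydroxyl across a vinyl group on C2, so a 1-arylallyl ether of O1 with a free C4a–OH (**11**) is one hydrogen-atom transfer away from ring B (**12**).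

## Retrosynthesis

**Target 14 back to 13 and 12.** The last two operations are cleavage of the ring C pivalate (**13** to **14**) and formation of the C7 propenyl C=C bond from the C7 aldehyde of **12**. The propenyl group is cut first because a conjugated aryl alkene accepts hydrogen atoms from metal hydrides more readily than a plain vinyl group and could not be present in the key step. The aldehyde is its natural placeholder: it is already present in the commercial ring A building block, and it makes the ring A phenol harder to oxidise. The pivalate keeps ring C from forming a quinone methide in every earlier step. The forward steps must give an E-selective ethylidenation of a non-enolisable aryl aldehyde and a mild ester cleavage.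

**12 back to 11 (key disconnection).** The O4–C3 bond and one C–H bond of the C3 methyl group are cut, which turns C3 and its methyl group into a vinyl group on C2. The neighbouring cut, O1–C2, would close the ring through a benzylic cation or quinone methide and would put C2 at risk. Cutting both C–O bonds to a catechol and a C3 dielectrophile would bring back the regiochemical problem of the two oxygens. The chosen cut removes ring B and one stereocentre and leaves C2 to be made on an open chain. The forward reaction must add O4–H across the alkene in the Markovnikov sense without ionising the allylic, benzylic C2–O1 ether (Brønsted acids, π-acids and zerovalent palladium would all do so), and it must place the methyl group trans to the aryl group.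

**11 back to 10, and 10 back to 9 and 6.** Removing a SEM group from O4 gives **10**; cutting O1–C2 gives the lithium aryloxide **9** (from phenol **8**) and the linear allylic carbonate **6**. An iridium-catalysed asymmetric allylic etherification forms exactly this branched aryl ether and sets C2 under ligand control. It is preferred to an SN2 displacement on a secondary benzylic allylic alcohol, which tends to give SN2′ products and partial racemisation. Three details are chosen to support it:
- The linear E carbonate is used instead of the branched racemic carbonate. Branched substrates react with this catalyst family largely with retention of their own configuration, so the ligand could not fully control C2.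
- A tert-butyl carbonate releases only tert-butoxide, which does not attack the pivalate.
- The acyloxy group on ring C makes the 1-arylallyl ether **10** reluctant to re-ionise.

O4 must be blocked, because the para phenoxide is the more acidic and would otherwise be allylated. SEM is chosen because an acetal cannot migrate to the neighbouring oxygen, as silyl and acyl groups do, and because fluoride removes it without acid.

**6 back to 5, 4, 2, 3 and 1.** The carbonate **6** comes from the cinnamyl-type alcohol **5**. This is the 1,3-transposed isomer of the vinyl carbinol **4**, made from the aldehyde **2** (pivalate of syringaldehyde **1**) and vinylmagnesium bromide **3**. A Wittig or Horner–Wadsworth–Emmons homologation followed by hydride reduction of the ester would also reduce the aryl pivalate. Grignard addition at low temperature spares it, and conjugation drives the transposition to the linear E alcohol.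

**8 back to 7.** The SEM ether **8** comes from 3,4-dihydroxy-5-methoxybenzaldehyde **7** by alkylation of the 4-hydroxyl, which is para to the formyl group and the more acidic of the two.

## Roads not taken

**Alternative 1:** Both aryl–oxygen bonds, O1–C8a and O4–C4a, are cut at once, taking ring A back to an aryne and ring B to a 1,2-dione. Fluoride would release the aryne from the silyl triflate A2, and the s-cis form of the dione A3 would add through both carbonyl oxygens in a hetero-Diels–Alder reaction to give the 1,4-benzodioxine A1.
- Merits: it is convergent; the heterocycle and both C–O(aryl) bonds arise in one step, and no protecting group is needed to distinguish the catechol oxygens. In the coupling phase it is shorter than the chosen plan.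
- Weak points: aryne and dione are both unsymmetrical, and the only bias is the inductive effect of the methoxy group. The two carbonyl oxygens are of similar nucleophilicity, so aryl and methyl may end up transposed. Open-chain 1,2-diones prefer the s-trans form and often react with arynes at carbon or by insertion. A1 has no stereocentre, so the tetrasubstituted, doubly oxygenated C2=C3 bond would have to be hydrogenated enantioselectively. Syn addition gives the cis isomer, so C2 would then have to be epimerised through the quinone methide after the phenol is freed. A2 also needs a multistep synthesis.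
- Comparison: the chosen plan spends a SEM group and two more steps on regiocontrol, but it sets C2 by catalyst control on an open chain and forms C3 directly trans.

**Alternative 2:** The O1–C8a bond is cut. The precursor A5 is an open-chain 1-aryl-2-aryloxypropan-1-ol that already holds both stereocentres and has a symmetrical 2,6-dimethoxyphenoxy group as ring A. Under blue light an acridinium photocatalyst would oxidise ring A to its radical cation, the C2 hydroxyl would attack C8a at a methoxy-bearing carbon, and the methoxy group would leave as its alcohol, giving A4 with both centres retained.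
- Merits: the symmetry of ring A removes the catechol regiochemistry problem, and the closure asks for no diastereoselectivity at all. In this respect it is better than the chosen plan, whose C3 selectivity rests on a single substituent.
- Weak points: A5 is a benzylic alcohol of the β-aryloxy type, and radical cations of such systems tend to fragment at the C2–C3 bond or to be oxidised to the aryl ketone. Ring C competes for the oxidant even as its tosylate. Intramolecular displacement of an unactivated methoxy group by a secondary alcohol is at the edge of what cation-radical-accelerated substitution has shown. The stereochemical work is only moved: A5 in its (1R,2R) form needs an asymmetric sequence of its own, of similar length.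
- Comparison: against the stereochemical security of that closure, the chosen plan sets a ring closure of a known reaction class, one catalytic asymmetric step, and no exposure of a benzylic C–O bond to a strongly oxidising photocatalyst.

**Alternative 3:** The O1–C2 bond is cut. The precursor A7 carries C3 as its only stereocentre in a 1-arylpropan-2-yl aryl ether. Two-electron anodic oxidation of the 4-alkyl-2,6-dimethoxyphenol (ring C) would give the para-quinone methide at C2, and the ring A hydroxyl on C8a would add to it to give A6, trans because the addition is reversible and the closing half-chair prefers both groups equatorial.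
- Merits: ring C needs no protecting group, the oxidant is the electrode, and A6 is already the free phenol with the C7 aldehyde. Only the olefination would remain, so the route is about two steps shorter than the chosen one. This is a real advantage in step economy.
- Weak points: A6 is itself a 4-alkyl-2,6-dimethoxyphenol with a benzylic hydrogen and should be oxidised at nearly the same potential as A7, so over-oxidation and ring opening compete. The quinone methide has a hydrogen at C3 and can tautomerise to an enol ether. A7 requires a secondary alkyl–aryl ether at the hindered para oxygen of ring A, made with clean inversion and with the catechol still to be differentiated.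
- Comparison: the chosen plan pays for the pivalate with two steps. In return, neither the substrate nor the product of its key step can form a quinone methide, and C2 is set by a catalyst and not by an equilibrium.

Key step: step 8

Assumption: the (Sa,S,S) phosphoramidite is taken to give the (S) ether **10**, by the facial preference this catalyst family shows with (E)-cinnamyl carbonates and heteroatom nucleophiles. If the sense proves opposite, the (Ra,R,R) ligand is used and nothing else changes.

## Route

Step 1
Reactants: 1 syringaldehyde (4-hydroxy-3,5-dimethoxybenzaldehyde)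
Product: 2 4-formyl-2,6-dimethoxyphenyl pivalate (2,2-dimethylpropanoate)
Conditions: PivCl (1.2 equiv), Et3N (1.5 equiv), DMAP (5 mol%), CH2Cl2, 0 °C to rt
Reagents that add atoms: pivaloyl chloride, CC(C)(C)C(Cl)=O
Why: DMAP-catalysed O-acylation of an acidic phenol; the pivalate is chosen because it withdraws electron density from ring C (less ionisation at the future C2) and is shielded by two ortho methoxy groups against the nucleophiles of steps 2, 6, 7 and 9.

Step 2
Reactants: 2 4-formyl-2,6-dimethoxyphenyl pivalate; 3 vinylmagnesium bromide
Product: 4 4-(1-hydroxyprop-2-en-1-yl)-2,6-dimethoxyphenyl pivalate (racemic)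
Conditions: CH2=CHMgBr (1.1 equiv), THF, −78 °C; aq. NH4Cl
Reagents that add atoms: none
Why: Grignard 1,2-addition; at −78 °C the formyl group should react far faster than the di-ortho-substituted aryl ester. The carbinol centre is racemic and is erased in step 3.

Step 3
Reactants: 4 4-(1-hydroxyprop-2-en-1-yl)-2,6-dimethoxyphenyl pivalate
Product: 5 4-[(1E)-3-hydroxyprop-1-en-1-yl]-2,6-dimethoxyphenyl pivalate
Conditions: Ph3SiOReO3 (2 mol%), Et2O, −50 °C to 0 °C
Reagents that add atoms: none
Why: Rhenium-oxo-catalysed 1,3-transposition of an allylic alcohol through the allyl perrhenate ([3,3] shift); conjugation with the arene should drive the equilibrium to the linear alcohol, and the chair-like shift gives the E alkene.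

Step 4
Reactants: 5 4-[(1E)-3-hydroxyprop-1-en-1-yl]-2,6-dimethoxyphenyl pivalate
Product: 6 4-{(1E)-3-[(tert-butoxycarbonyl)oxy]prop-1-en-1-yl}-2,6-dimethoxyphenyl pivalate
Conditions: Boc2O (1.3 equiv), DMAP (10 mol%), CH2Cl2, 0 °C to rt
Reagents that add atoms: di-tert-butyl dicarbonate, CC(C)(C)OC(=O)OC(=O)OC(C)(C)C
Why: DMAP-catalysed O-acylation to the allylic tert-butyl carbonate; the tert-butyl group is chosen so that the alkoxide released on ionisation in step 6 is tert-butoxide, which should neither transesterify the carbonate nor attack the pivalate.

Step 5
Reactants: 7 3,4-dihydroxy-5-methoxybenzaldehyde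
Product: 8 3-hydroxy-5-methoxy-4-{[2-(trimethylsilyl)ethoxy]methoxy}benzaldehyde
Conditions: K2CO3 (1.05 equiv), SEMCl (1.0 equiv), DMF, 0 °C
Reagents that add atoms: 2-(trimethylsilyl)ethoxymethyl chloride, C[Si](C)(C)CCOCCl
Why: Regioselective Williamson-type O-alkylation; one equivalent of carbonate deprotonates only the 4-hydroxyl, which is para to the formyl group and clearly more acidic than the 3-hydroxyl, and this phenoxide is alkylated. The acetal-type SEM group cannot migrate to the neighbouring oxygen under the basic conditions of step 6.

Step 6
Reactants: 8 3-hydroxy-5-methoxy-4-{[2-(trimethylsilyl)ethoxy]methoxy}benzaldehyde; 6 4-{(1E)-3-[(tert-butoxycarbonyl)oxy]prop-1-en-1-yl}-2,6-dimethoxyphenyl pivalate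
Product: 10 4-[(1S)-1-(5-formyl-3-methoxy-2-{[2-(trimethylsilyl)ethoxy]methoxy}phenoxy)prop-2-en-1-yl]-2,6-dimethoxyphenyl pivalate, via lithium aryloxide 9 (not isolated)
Conditions: 8 (1.3 equiv), LiOtBu (1.3 equiv), THF, 0 °C; then 6 (1.0 equiv) and the catalyst pre-formed from [Ir(cod)Cl]2 (2 mol%), (Sa,S,S)-O,O′-(1,1′-binaphthyl-2,2′-diyl) N,N-bis(1-phenylethyl)phosphoramidite (4 mol%) and n-PrNH2 (THF, 50 °C, volatiles removed), THF, 25–50 °C; aq. NH4Cl
Reagents that add atoms: lithium tert-butoxide, [Li+].CC(C)(C)[O-] (its lithium stays in intermediate 9 only)
Why: Iridium-catalysed asymmetric allylic etherification of a linear cinnamyl-type carbonate with an aryloxide; the cyclometalated iridium–phosphoramidite complex ionises 6 to one allyl complex and the aryloxide attacks the aryl-bearing terminus anti to the metal, giving the branched ether with the future C2 set by the ligand. Only the meta oxygen (the future O1) can react because O4 is blocked, and the acyloxy group on ring C should make 10 slow to re-ionise.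

Step 7
Reactants: 10 4-[(1S)-1-(5-formyl-3-methoxy-2-{[2-(trimethylsilyl)ethoxy]methoxy}phenoxy)prop-2-en-1-yl]-2,6-dimethoxyphenyl pivalate
Product: 11 4-[(1S)-1-(5-formyl-2-hydroxy-3-methoxyphenoxy)prop-2-en-1-yl]-2,6-dimethoxyphenyl pivalate
Conditions: TBAF (3 equiv, 1 M in THF), THF, 0 °C to 40 °C; aq. NH4Cl
Reagents that add atoms: none
Why: Fluoride-induced fragmentation of the SEM ether (attack at silicon, loss of ethene and formaldehyde) releases a phenoxide that is a good leaving group because it is para to the formyl group. The conditions are not acidic, so the allylic benzylic ether is safe, and the shielded pivalate should survive.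

Step 8
Reactants: 11 4-[(1S)-1-(5-formyl-2-hydroxy-3-methoxyphenoxy)prop-2-en-1-yl]-2,6-dimethoxyphenyl pivalate
Product: 12 4-[(2R,3R)-7-formyl-5-methoxy-3-methyl-2,3-dihydro-1,4-benzodioxin-2-yl]-2,6-dimethoxyphenyl pivalate
Conditions: Co(salen) [C32H46CoN2O2, the divalent cobalt complex of N,N′-bis(3,5-di-tert-butylsalicylidene)ethane-1,2-diamine] (5 mol%), N-fluoro-2,4,6-trimethylpyridinium tetrafluoroborate (1.5 equiv), PhSiH3 (1.5 equiv), PhCF3, 0 °C, argon; aq. NaHCO3
Reagents that add atoms: none
Why: This is the cobalt-salen, silane and N-fluoropyridinium hydroalkoxylation of an unactivated alkene (a Mukaiyama-type hydrogen-atom-transfer hydrofunctionalisation with radical–polar crossover), used in its known intramolecular form with a phenol as the oxygen nucleophile. The N–F salt oxidises divalent cobalt to a trivalent cobalt fluoride, PhSiH3 converts it into a trivalent cobalt hydride, and the hydride gives a hydrogen atom to the terminal CH2 of the vinyl group, which fixes the Markovnikov sense and creates the C3 methyl group. The secondary C3 radical is captured by cobalt, the alkylcobalt is oxidised to the tetravalent level, and the O4 phenol displaces cobalt at C3 while its proton goes to the collidine. Ring B closes in the 6-exo mode with respect to the alkene (O4 bonds to the internal carbon and the former CH2 stays outside the ring). C3 is controlled by the C2 stereocentre from step 6: the two C3-epimeric organocobalt species interconvert by reversible Co–C homolysis, and the displacement should prefer the half-chair in which the C2 aryl group and the new methyl group are both pseudo-equatorial, which leads to the trans (2R,3R) product. The step also needs chemoselectivity: the reagents are neither Brønsted- nor π-acidic, so the allylic, benzylic C2–O1 ether is not ionised; the vinyl group is the only C=C bond because the propenyl group is still an aldehyde; the pivalate keeps ring C from being oxidised and the formyl group makes the ring A phenol harder to oxidise and more acidic. Capture of the C3 radical by cobalt has to outrun β-scission of C2–O1 and a 1,2-aryl shift, which is why the reaction is run cold with a cobalt mediator and not as a tin or thiol chain.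

Step 9
Reactants: 12 4-[(2R,3R)-7-formyl-5-methoxy-3-methyl-2,3-dihydro-1,4-benzodioxin-2-yl]-2,6-dimethoxyphenyl pivalate
Product: 13 2,6-dimethoxy-4-{(2R,3R)-5-methoxy-3-methyl-7-[(1E)-prop-1-en-1-yl]-2,3-dihydro-1,4-benzodioxin-2-yl}phenyl pivalate
Conditions: 5-(ethylsulfonyl)-1-phenyl-1H-tetrazole (1.4 equiv), KN(SiMe3)2 (1.3 equiv), DME, −60 °C; then 12, −60 °C to rt; aq. NH4Cl
Reagents that add atoms: 5-(ethylsulfonyl)-1-phenyl-1H-tetrazole, CCS(=O)(=O)c1nnnn1c1ccccc1
Why: Julia–Kocienski olefination; the metalated sulfone adds to the non-enolisable aldehyde, and Smiles rearrangement with loss of SO2 and the tetrazolone gives the disubstituted alkene, expected to be mainly E with potassium in DME. The aldehyde is far more electrophilic than the shielded pivalate, and neither stereocentre bears an acidic hydrogen.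

Step 10
Reactants: 13 2,6-dimethoxy-4-{(2R,3R)-5-methoxy-3-methyl-7-[(1E)-prop-1-en-1-yl]-2,3-dihydro-1,4-benzodioxin-2-yl}phenyl pivalate
Product: 14 2,6-dimethoxy-4-{(2R,3R)-5-methoxy-3-methyl-7-[(1E)-prop-1-en-1-yl]-2,3-dihydro-1,4-benzodioxin-2-yl}phenol (target)
Conditions: NaOMe (2 equiv), MeOH/THF, 0 °C to rt; aq. NH4Cl as soon as 13 is consumed
Reagents that add atoms: none
Why: Methanolysis of an aryl ester (transesterification with the aryloxide as leaving group), which leaves the E-propenyl group and the dioxane untouched. It is kept cold and short so that the liberated phenoxide, which is para to C2–O1, is not given time to open ring B through the quinone methide.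

## Compound list

1 | syringaldehyde (4-hydroxy-3,5-dimethoxybenzaldehyde) | COc1cc(C=O)cc(OC)c1O | starting material
2 | 4-formyl-2,6-dimethoxyphenyl pivalate | O=Cc1cc(OC)c(OC(=O)C(C)(C)C)c(OC)c1 | intermediate
3 | vinylmagnesium bromide | C=C[Mg]Br | starting material
4 | 4-(1-hydroxyprop-2-en-1-yl)-2,6-dimethoxyphenyl pivalate (racemic) | OC(C=C)c1cc(OC)c(OC(=O)C(C)(C)C)c(OC)c1 | intermediate
5 | 4-[(1E)-3-hydroxyprop-1-en-1-yl]-2,6-dimethoxyphenyl pivalate | OC/C=C/c1cc(OC)c(OC(=O)C(C)(C)C)c(OC)c1 | intermediate
6 | 4-{(1E)-3-[(tert-butoxycarbonyl)oxy]prop-1-en-1-yl}-2,6-dimethoxyphenyl pivalate | CC(C)(C)OC(=O)OC/C=C/c1cc(OC)c(OC(=O)C(C)(C)C)c(OC)c1 | intermediate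
7 | 3,4-dihydroxy-5-methoxybenzaldehyde | COc1cc(C=O)cc(O)c1O | starting material
8 | 3-hydroxy-5-methoxy-4-{[2-(trimethylsilyl)ethoxy]methoxy}benzaldehyde | O=Cc1cc(O)c(OCOCC[Si](C)(C)C)c(OC)c1 | intermediate
9 | lithium 5-formyl-3-methoxy-2-{[2-(trimethylsilyl)ethoxy]methoxy}phenolate | [Li+].[O-]c1cc(C=O)cc(OC)c1OCOCC[Si](C)(C)C | intermediate (not isolated)
10 | 4-[(1S)-1-(5-formyl-3-methoxy-2-{[2-(trimethylsilyl)ethoxy]methoxy}phenoxy)prop-2-en-1-yl]-2,6-dimethoxyphenyl pivalate | O=Cc1cc(OC)c(OCOCC[Si](C)(C)C)c(c1)O[C@H](c1cc(OC)c(OC(=O)C(C)(C)C)c(OC)c1)C=C | intermediate
11 | 4-[(1S)-1-(5-formyl-2-hydroxy-3-methoxyphenoxy)prop-2-en-1-yl]-2,6-dimethoxyphenyl pivalate | O=Cc1cc(OC)c(O)c(c1)O[C@H](c1cc(OC)c(OC(=O)C(C)(C)C)c(OC)c1)C=C | intermediate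
12 | 4-[(2R,3R)-7-formyl-5-methoxy-3-methyl-2,3-dihydro-1,4-benzodioxin-2-yl]-2,6-dimethoxyphenyl pivalate | O=Cc1cc(OC)c2c(c1)O[C@H](c1cc(OC)c(OC(=O)C(C)(C)C)c(OC)c1)[C@@H](C)O2 | intermediate
13 | 2,6-dimethoxy-4-{(2R,3R)-5-methoxy-3-methyl-7-[(1E)-prop-1-en-1-yl]-2,3-dihydro-1,4-benzodioxin-2-yl}phenyl pivalate | C/C=C/c1cc(OC)c2c(c1)O[C@H](c1cc(OC)c(OC(=O)C(C)(C)C)c(OC)c1)[C@@H](C)O2 | intermediate
14 | 2,6-dimethoxy-4-{(2R,3R)-5-methoxy-3-methyl-7-[(1E)-prop-1-en-1-yl]-2,3-dihydro-1,4-benzodioxin-2-yl}phenol | C/C=C/c1cc(OC)c2c(c1)O[C@H](c1cc(OC)c(O)c(OC)c1)[C@@H](C)O2 | target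

## Step count and least certain steps

Total step count: 10. Longest linear sequence: 9 steps (steps 1, 2, 3, 4, 6, 7, 8, 9, 10, from syringaldehyde); step 5 is a one-step branch.

**Step 8 (key step).** Three things can go wrong:
- Loss of the C3 radical before O4 bonds, by β-scission of the C2–O1 ether or by a cation-like 1,2-hydride shift from C2, both favoured because C2 is benzylic and oxygen-bearing.
- Poor facial selectivity at C3, since the C2 aryl group is the only control element.
- Reduction of the formyl group by the silane.

A wrong C3 epimer cannot be corrected by equilibration: epimerising C2 in its place would lead into the enantiomeric trans series, so the isomers would have to be separated. The fallback replaces the radical addition by a polar one and sets out from **11**. Iodoetherification (I2, NaHCO3, MeCN, 0 °C) should close ring B 6-exo, reversibly and therefore in favour of the trans isomer, to 4-[(2R,3S)-7-formyl-3-(iodomethyl)-5-methoxy-2,3-dihydro-1,4-benzodioxin-2-yl]-2,6-dimethoxyphenyl pivalate F1. Radical deiodination (Bu3SnH, AIBN, toluene, 80 °C) then turns the iodomethyl group into the C3 methyl group and returns to the route at **12**.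

**Step 6.** The likely failures are a poor branched-to-linear ratio or erosion of enantiopurity by re-ionisation of the product, because the aryloxide of **8** is hindered, only moderately nucleophilic and a fair leaving group. The fallback forms O1–C2 by SN2 displacement and sets out from **4**. Katsuki–Sharpless epoxidation used as a kinetic resolution (Ti(OiPr)4, D-(−)-diisopropyl tartrate, tBuOOH, 4 Å sieves, CH2Cl2, −20 °C) should leave 4-[(1R)-1-hydroxyprop-2-en-1-yl]-2,6-dimethoxyphenyl pivalate F2. The (S) enantiomer is consumed as 4-{(R)-hydroxy[(2S)-oxiran-2-yl]methyl}-2,6-dimethoxyphenyl pivalate F3 and separated. A Mitsunobu reaction of F2 with phenol **8** (PPh3, diisopropyl azodicarboxylate, toluene, 0 °C) inverts the carbinol centre and returns to the route at **10**; steps 3, 4 and 6 are then not needed.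

**Step 7.** The danger is loss of the pivalate to basic fluoride, after which the ring C phenoxide could expel O1 and destroy C2, or incomplete cleavage of the hindered SEM ether. The fallback changes the blocking group on O4 and the way it is removed, and sets out from **7**. MOMCl with K2CO3 in DMF gives 3-hydroxy-5-methoxy-4-(methoxymethoxy)benzaldehyde F4. Coupling with **6** under the conditions of step 6 gives 4-{(1S)-1-[5-formyl-3-methoxy-2-(methoxymethoxy)phenoxy]prop-2-en-1-yl}-2,6-dimethoxyphenyl pivalate F5. The phenolic acetal is then cleaved on NaHSO4 supported on SiO2 in CH2Cl2 at rt, which returns to the route at **11**.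

**Step 9.** The risk is incomplete E selectivity, since aryl aldehydes respond to counter-ion and solvent in the Julia–Kocienski reaction, and to a lesser degree acylation of the sulfonyl carbanion by the pivalate. The fallback separates bond formation from geometry control and sets out from **12**. A Wittig reaction with the ylide from ethyltriphenylphosphonium bromide and KN(SiMe3)2 in THF gives **13** together with 2,6-dimethoxy-4-{(2R,3R)-5-methoxy-3-methyl-7-[(1Z)-prop-1-en-1-yl]-2,3-dihydro-1,4-benzodioxin-2-yl}phenyl pivalate F6. The mixture is then equilibrated to the more stable E isomer with PdCl2(MeCN)2 (5 mol%, divalent palladium) in CH2Cl2, which returns to the route at **13**.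

## Further compounds

F1 | step 8 | 4-[(2R,3S)-7-formyl-3-(iodomethyl)-5-methoxy-2,3-dihydro-1,4-benzodioxin-2-yl]-2,6-dimethoxyphenyl pivalate | O=Cc1cc(OC)c2c(c1)O[C@H](c1cc(OC)c(OC(=O)C(C)(C)C)c(OC)c1)[C@@H](CI)O2
F2 | step 6 | 4-[(1R)-1-hydroxyprop-2-en-1-yl]-2,6-dimethoxyphenyl pivalate | O[C@@H](c1cc(OC)c(OC(=O)C(C)(C)C)c(OC)c1)C=C
F3 | step 6 | 4-{(R)-hydroxy[(2S)-oxiran-2-yl]methyl}-2,6-dimethoxyphenyl pivalate | O[C@H](c1cc(OC)c(OC(=O)C(C)(C)C)c(OC)c1)[C@@H]1CO1
F4 | step 7 | 3-hydroxy-5-methoxy-4-(methoxymethoxy)benzaldehyde | O=Cc1cc(O)c(OCOC)c(OC)c1
F5 | step 7 | 4-{(1S)-1-[5-formyl-3-methoxy-2-(methoxymethoxy)phenoxy]prop-2-en-1-yl}-2,6-dimethoxyphenyl pivalate | O=Cc1cc(OC)c(OCOC)c(c1)O[C@H](c1cc(OC)c(OC(=O)C(C)(C)C)c(OC)c1)C=C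
F6 | step 9 | 2,6-dimethoxy-4-{(2R,3R)-5-methoxy-3-methyl-7-[(1Z)-prop-1-en-1-yl]-2,3-dihydro-1,4-benzodioxin-2-yl}phenyl pivalate | C/C=C\c1cc(OC)c2c(c1)O[C@H](c1cc(OC)c(OC(=O)C(C)(C)C)c(OC)c1)[C@@H](C)O2
A1 | alternative 1 | 2-[4-(benzyloxy)-3,5-dimethoxyphenyl]-7-(1,3-dioxolan-2-yl)-5-methoxy-3-methyl-1,4-benzodioxine | CC1=C(c2cc(OC)c(OCc3ccccc3)c(OC)c2)Oc2cc(C3OCCO3)cc(OC)c2O1
A2 | alternative 1 | 5-(1,3-dioxolan-2-yl)-3-methoxy-2-(trimethylsilyl)phenyl trifluoromethanesulfonate | COc1cc(C2OCCO2)cc(OS(=O)(=O)C(F)(F)F)c1[Si](C)(C)C
A3 | alternative 1 | 1-[4-(benzyloxy)-3,5-dimethoxyphenyl]propane-1,2-dione | CC(=O)C(=O)c1cc(OC)c(OCc2ccccc2)c(OC)c1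
A4 | alternative 2 | 4-[(2R,3R)-7-(1,3-dioxolan-2-yl)-5-methoxy-3-methyl-2,3-dihydro-1,4-benzodioxin-2-yl]-2,6-dimethoxyphenyl 4-methylbenzenesulfonate | O1CCOC1c1cc(OC)c2c(c1)O[C@H](c1cc(OC)c(OS(=O)(=O)c3ccc(C)cc3)c(OC)c1)[C@@H](C)O2
A5 | alternative 2 | 4-{(1R,2R)-2-[4-(1,3-dioxolan-2-yl)-2,6-dimethoxyphenoxy]-1-hydroxypropyl}-2,6-dimethoxyphenyl 4-methylbenzenesulfonate | C[C@@H](Oc1c(OC)cc(C2OCCO2)cc1OC)[C@H](O)c1cc(OC)c(OS(=O)(=O)c2ccc(C)cc2)c(OC)c1
A6 | alternative 3 | (2R,3R)-2-(4-hydroxy-3,5-dimethoxyphenyl)-5-methoxy-3-methyl-2,3-dihydro-1,4-benzodioxine-7-carbaldehyde | O=Cc1cc(OC)c2c(c1)O[C@H](c1cc(OC)c(O)c(OC)c1)[C@@H](C)O2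
A7 | alternative 3 | 3-hydroxy-4-{[(2R)-1-(4-hydroxy-3,5-dimethoxyphenyl)propan-2-yl]oxy}-5-methoxybenzaldehyde | O=Cc1cc(OC)c(O[C@H](C)Cc2cc(OC)c(O)c(OC)c2)c(O)c1
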